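(The readings come from a simulation for substances that don't exist; scatter was added.)

**Counting chains.** The easy mistake is to count one chain per pre-initiator charged. Follow one molecule: pre-initiator becomes initiator, which then meets free monomer or impurity, and the second path begins no chain. The elm run, with impurity above pre-initiator, still put 17% into chains by 12.0 h, so this fork is a contest, not a strict titration. In our flask the impurity is the smaller charge, so as a first reckoning we take it as wholly consumed, and 0.270 mM is our count of chains: the excess, pre-initiator charged less impurity consumed.

| flask | free monomer | pre-initiator | impurity | remark | time |
|---|---|---|---|---|---|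
| maple | 0.068 M (fed, over 15 min) | 0.68 mM | 0.57 mM | run made earlier |  |
| elm | 0.068 M (fed, over 15 min) | 0.68 mM | 0.90 mM | run made earlier |  |
| flask | 0.068 M (fed, over 15 min) | 0.68 mM | 0.41 mM |  | 20 h |

- maple (time / h: monomer in chains / %, free monomer / %): 2.00: 4, 97; 4.00: 11, 88; 6.00: 19, 79; 8.00: 25, 73; 10.0: 29, 68; 12.0: 37, 63
- elm (time / h: monomer in chains / %, free monomer / %): 0.833: 2, 96; 2.50: 1, 98; 4.00: 3, 98; 6.00: 7, 93; 10.0: 11, 85; 12.0: 17, 81

(scatter of a reading: 1.5 percentage points)

- in percentages every species weighs as the free monomer in it: one homo dimer counts as two
- the average divides the monomer in chains by the number of chains begun, living and dead together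
- the analysis behind the earlier runs scatters by 1.5 percentage points, standard deviation
- what may be going on: free monomer + initiator -> living end + monomer in chains; free monomer + living end -> monomer in chains + living end; 2 free monomer -> homo dimer; initiator + impurity -> spent initiator; pre-initiator -> initiator
- the earlier runs do not show the number of chains; that part of a forecast is a guess

- average number of monomer units in a chain (chains begun, living or dead) at 20 h
- part of the free monomer that has reacted at 20 h

**What matters.** The average is monomer in chains over the excess. An error of one percent in the free monomer charge moves it by as much, but in the flask the same error moves the excess by 1.52 percent for impurity and 2.52 percent for pre-initiator. The feed of 15 min is short beside 20 h, and maple's 37% and 63% account for its charge, so we drop both feed and homo dimer.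

**Our number.** Maple lost free monomer at 0.0385 /h, lag included, on an excess of 0.110 mM. Scaling this pseudo-first-order rate by the excess, our flask runs at 0.0945 /h, which gives 84.9% reacted and an average of 214.

**The check.** The forecast, lower than ours at 135 and 66%, holds that “initiator is shared between monomer and impurity”. The flask gives 198 and 80.1%.

    free monomer + initiator → living end + monomer in chains (k = 0.0840 /M/s)
    free monomer + living end → monomer in chains + living end, rate k2*[living end]*[free monomer] (k = 0.0870 /M/s)
    2 free monomer → homo dimer (k = 3.70 × 10⁻⁶ /M/s)
    initiator + impurity → spent initiator (k = 120 /M/s)
    pre-initiator → initiator (k = 4.00 × 10⁻⁴ /s)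

**Still moving.** At 20.0 h the flask holds 2.71 × 10⁻⁴ M of living ends, matching the excess, with 0.20% of its impurity left; 78.9% in chains over the excess gives 199. A further flask, like ours but with 7.0 × 10⁻⁴ M of impurity, keeps 15% of it at 20.0 h, so its excess is 0.0825 mM, near its 8.25 × 10⁻⁵ M of living ends. Our flask has not come to rest, with 20% of its free monomer still there. Ten times as long, its living ends still stand at 2.71 × 10⁻⁴ M, while free monomer falls to 0%, the reacted part reaches 100% and the average reaches 248.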